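If a closed flask stops changing long before the run ends, what is left to compare between set-ups?

| flask | starting material | partner | second substrate | remark | time |
|---|---|---|---|---|---|
| epsilon | 0.20 M | 1.05 equiv | 1 equiv | run made earlier |  |
| zeta | 0.20 M | 1.05 equiv | 0.50 equiv | run made earlier |  |
| theta | 0.20 M | 1.05 equiv | 2 equiv | run made earlier |  |
| larch | 0.20 M | 1.05 equiv | 1.00 equiv | one stirred flow tank at steady state, fed with the mixture as stated, mean residence time 5.0 min |  |
| ash | 0.20 M | 1.05 equiv | 1.00 equiv | a closed flask charged with all of it at once and left for 5.0 min | 5.0 min |
| maple | 0.20 M | 1.05 equiv | 1.00 equiv (fed, over 4.00 min) | all but second substrate at the start; second substrate goes in evenly over 4.00 min, the run ends at 5.0 min | 5.0 min |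
| oak | 0.20 M | 1.05 equiv (fed, over 4.00 min) | 1.00 equiv | all but partner at the start; partner goes in evenly over 4.00 min, the run ends at 5.0 min | 5.0 min |

| run | time / min | target / % | starting material / % |
|---|---|---|---|
| epsilon | 0.200 | 71.5 | 27.9 |
| epsilon | 0.667 | 78.3 | 22.2 |
| epsilon | 1.00 | 78.5 | 22.4 |
| epsilon | 1.50 | 78.6 | 21.3 |
| epsilon | 2.50 | 78.2 | 21.4 |
| epsilon | 3.00 | 78.4 | 21.6 |
| zeta | 0.200 | 77.6 | 21.9 |
| zeta | 0.667 | 81.5 | 18.3 |
| zeta | 1.00 | 82.2 | 17.8 |
| zeta | 1.50 | 82.4 | 18.2 |
| zeta | 2.50 | 82.3 | 17.9 |
| zeta | 3.00 | 82.6 | 18.2 |
| theta | 0.200 | 61.7 | 38.4 |
| theta | 0.667 | 71.5 | 28.3 |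
| theta | 1.00 | 71.9 | 27.9 |
| theta | 1.50 | 72.4 | 27.5 |
| theta | 2.50 | 72.5 | 28.4 |
| theta | 3.00 | 72.5 | 27.5 |

(scatter of a reading: 0.3 percentage points)

- the stated concentrations are those of everything mixed, before any reaction; amounts are the same in each set-up
- reactions considered so far: starting material + partner <-> target; second substrate + partner <-> second product
- the feed brings no volume worth counting
- the earlier runs were made in a closed, stirred flask

- the set-up with the highest amount of target at the outlet or at the end, in percent of the starting material put in ("none" if the first two lie within 2 percentage points) (larch / ash / maple / oak / none)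
- amount of target at the outlet or at the end, in percent of the starting material put in, larch
- amount of target at the outlet or at the end, in percent of the starting material put in, ash
- amount of target at the outlet or at the end, in percent of the starting material put in, maple
- amount of target at the outlet or at the end, in percent of the starting material put in, oak

**What do the readings show?** In epsilon, target reads 78.5% at 1.00 min and 78.4% at 3.00 min, so it has stopped within the scatter, with 21.6% of the starting material still there. I read that stop as a balance, an equilibrium. With 0.50 equiv of second substrate the stop reads 82.6%, and with 2 equiv it reads 72.5%.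

**How fast is the stop reached?** In epsilon the gap to the stop begins at 78.4% and is 6.9 percentage points at 0.200 min. If it shrinks exponentially, the closing time τ (the relaxation time), in which the gap falls by a factor e, is 0.0823 min.

**And ash?** Ash has the charge of epsilon, and its 5.0 min is 60.8 closing times, so I put it at the stop of epsilon, 78.4%.

**Maple and oak end with feeding still going on?** No. Feeding ends at 4.00 min, which leaves 1.00 min, or 12.2 closing times. I put both at the stop as well.

**Then why not larch too?** Fresh feed keeps arriving in larch, so I follow one molecule in the tank. It either closes on the balance, at rate 1/τ, or is washed out, at rate 1/θ, where θ is the mean residence time, 5.0 min. The leak L, the chance of leaving before closing, τ/(τ+θ), is 1.62%. My larch is therefore 77.1%. That stands 1.3 points under my other three, less than the margin of 2 points, so my best is none.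

**Where is that weakest?** The τ comes from the wide early gap, and closing may be slower near the stop.

The forecast gives 75.5% for larch, 78.4% for ash, 78.4% for maple and 78.3% for oak, with best none; of maple and oak it says “order of addition is forgotten”. It sets larch lower than my 77.1%, and for ash, maple and oak we differ by no more than 0.1 points.

The flask gives 76.5% for larch, 78.3% for ash, 78.3% for maple and 78.3% for oak, with best none.

    starting material + partner ⇌ target (K = 180 M⁻¹, k = 3.10 M⁻¹ s⁻¹)
    second substrate + partner ⇌ second product (K = 10.0 M⁻¹, k = 9.70 M⁻¹ s⁻¹)

Larch's shortfall against ash is a leak of 2.29%, not my 1.62%, so the closing time read back from it is 0.117 min, longer than my 0.0823 min but far shorter than the residence time of 5.0 min. Maple has 8.55 of these closing times after its feed ends, and leaving it ten times as long changes nothing, with target at 78.3% after 50.0 min.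

Readings and results stem from a simulated flask for substances that don't exist, and the scatter is random.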